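Atom numbering used throughout: C1 is the quaternary carbinol carbon, C7 its benzoyloxymethyl carbon, C2=C3 the alkene, C4 the benzoate carbon, C5 and C6 the free secondary carbinols (C6 next to C1). O1, O4, O5, O6 and O7 are the oxygens on those carbons. The "top face" is the face of the C1 hydroxyl.

## Analysis of the target

Kweichowenol B (17) is a cyclohex-2-ene with four contiguous oxygenated ring carbons (C4, C5, C6, C1) and one exocyclic oxygenated carbon (C7). Its configuration is (1R,4S,5S,6S): every vicinal pair of ring oxygens is trans (O1/O6, O6/O5, O5/O4), so O1 and O5 lie on the top face and C7, O6 and O4 on the bottom face. Two benzoates sit next to free hydroxyls (O4 beside O5; O7 beside O1 and O6), so base invites acyl migration. The C4 ester is allylic and the C1 alcohol is tertiary and allylic, so strong acid invites ionisation. The synthesis is hard for two reasons: a quaternary carbinol has to be set in absolute terms together with three secondary centres, and five oxygens must be told apart so that only O4 and O7 are acylated. The feature the plan rests on is that C1 lies between two two-carbon arms, C2=C3 and C6–C5, which both end at C4. With C5–C6 as an alkene and C4 as a carbonyl carbon the ring is a 4-substituted 4-hydroxycyclohexa-2,5-dienone, a dearomatised para-substituted phenol in which C1 sits on a mirror plane and is prochiral. Oxidising one of the two enantiotopic alkenes fixes C1, and the C1 hydroxyl can steer that oxidation to its own face.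

## Retrosynthetic reasoning

17 from 16. The last disconnection is the pair of Si–O bonds of a disiloxane bridge across O5 and O6. A silicon bridge is chosen because it can be removed under slightly acidic, non-basic conditions, so no alkoxide is formed next to either benzoate.

16 from 15 and 7, and 15 from 14. The O4–acyl bond is cut (benzoylation of 15 with benzoyl chloride 7), then the C4–H bond (hydride addition to ketone 14). C4 is placed last among the stereocentres because its configuration can be taken from C5: with O5 and O6 locked equatorial by the bridge, axial hydride delivery gives the trans C4/C5 arrangement. The forward steps must reduce 1,2 and not 1,4, and must acylate only O4, which is easy because O1 is tertiary and O5 and O6 are tied up.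

14 from 13. The bridge is introduced on the keto triol 13. A trans-fused seven-membered disiloxane can only span the two secondary, diequatorial hydroxyls, so one reagent both differentiates O5/O6 from O1 and rigidifies the ring for the reduction.

13 from 10. The C6–O bond is cut and the C4 ketone is returned to its dimethyl ketal, which leads to the syn epoxide 10. C6 is the carbon to attack because the C7 benzoate of 10 sits on the face opposite the oxirane and is one carbon away from C6. Its carbonyl oxygen can displace the oxirane oxygen at C6 with inversion through a six-membered ring, while C5 keeps its oxygen and configuration. This converts the cis oxirane into the trans O5/O6 diol with O6 trans to O1, and it needs the oxirane to be syn to the C1 hydroxyl.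

10 from 8 and 9 (key disconnection). Both C–O bonds of the oxirane are cut, which gives the achiral dienol 8 and tert-butyl hydroperoxide 9. In 8 the two alkenes are enantiotopic and both are allylic to the C1 hydroxyl. A chiral catalyst that binds that hydroxyl can therefore choose one alkene and deliver oxygen to the hydroxyl face, creating C1, C5 and C6 in one operation.

8 from 6 and 7, 6 from 5, and 5 from 2 and 3. The primary ester is cut (selective acylation of diol 6 with 7). The C7–O bond is traced to a C7–Si bond in 5 (oxidative cleavage with retention of the carbon skeleton), and the C1–C7 bond is cut to give the dienone ketal 2 and the Grignard reagent 4 made from chlorosilane 3. A silicon-masked hydroxymethyl nucleophile is used because it adds 1,2 to the ketone under non-acidic conditions and is unmasked under buffered conditions that the acid-labile ketal survives.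

2 from 1. The ketal carbon is traced back to the methoxy-bearing carbon of 4-methoxyphenol 1 by oxidative dearomatisation, so all six ring carbons and O4 come from a cheap aromatic compound.

## Alternatives that were turned down

Alternative 1: The ring is disconnected at C4–C5 and C1–C6, giving 3-hydroxy-2H-pyran-2-one (A1) as diene and (E)-hex-3-ene-2,5-dione (A2) as dienophile. In the forward direction an amine base converts A1 into its dienolate, and [4+2] addition to A2 closes the carbocycle inside the bridged lactone A3.
- For it: one step makes two C–C bonds, the ring and all four stereocentres. The lactone bridge ties the future C7 and O4 to the same face, as 17 requires, and the E geometry of A2 becomes the trans C5/C6 relationship. Base-catalysed asymmetric cycloadditions of hydroxypyrones to electron-poor alkenes are an established class.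
- Against it: C5 and C6 arrive as acetyl-bearing carbons, so a double Baeyer–Villiger oxidation is needed in a molecule that also holds a strained alkene (competing epoxidation) and a bridged lactone prone to decarboxylative cycloreversion. Because A2 is trans, one acetyl ends syn to the etheno bridge and the other syn to the lactone bridge, so the endo rule cannot say which diastereomer forms and the catalyst alone must decide. After the oxidation O5 and O6 are acetates, the positions that must end free, while O4 and O7 (from lactone reduction) must be benzoylated; this forces an acetate-versus-benzoate differentiation.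
- Comparison: it is stronger on bond construction and guarantees the C7/O4 cis relationship, which the chosen plan obtains from a reduction. The chosen plan makes no ring C–C bond at all, places every ring oxygen as oxygen, and reaches the final acylation pattern with fewer redox and protecting-group corrections.

Alternative 2: The C1–C6 bond is cut, giving the acyclic (Z)-configured keto aldehyde A4, which carries both benzoates and a silyl ether at O5. A chiral triazolium-derived carbene turns the C6 aldehyde into an acyl-anion equivalent that adds to the C1 ketone and closes the six-membered α-ketol A5.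
- For it: after A5 only a C6 ketone reduction (which the C1 hydroxyl could direct from its own face, giving the trans O1/O6 pair) and a desilylation remain, so its end game is shorter than the chosen one. Both benzoates are in place from the start, and intramolecular aldehyde–ketone benzoin closures to six-membered tertiary α-ketols are well documented.
- Against it: A4 must be made as a single enantiomer with C4 and C5 already set, which needs its own chiral-pool or asymmetric sequence. Its Z enone can isomerise to the E form, which cannot cyclise. The O4 benzoate is β to the aldehyde and vinylogously β to the ketone, so the basic carbene conditions invite E1cB loss of benzoate, and the α-silyloxy aldehyde can epimerise. The catalyst must also override or match two existing stereocentres.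
- Comparison: it is stronger after the key step, weaker before it. The chosen plan puts its risk into one step on an achiral, robust precursor (8) that is four steps from a phenol, and pays with a longer end game.

Alternative 3: The C1–O and C4–O bonds are cut together, giving the 1-substituted cyclohexa-1,3-diene A6 (free O5 hydroxyl, silyl ether at O6). Sensitised photooxygenation adds dioxygen across C1 and C4 and gives the endoperoxide A7, leaving C2=C3 in place.
- For it: two C–O bonds and the alkene position are set in one metal-free step, and the quaternary oxygenated centre forms without any manipulation at C1. On directness of oxygenation it is stronger than the chosen plan.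
- Against it: the bridge forces O1 and O4 onto the same face, whereas 17 has them on opposite faces, so after O–O reduction C4 must be inverted. An esterification with inversion could do this and install the benzoate, but it would have to work beside a free O5 hydroxyl and a tertiary allylic O1 hydroxyl. A6 is a trans-5,6-dioxygenated cyclohexadiene that can aromatise by loss of an oxygen substituent, must be supplied enantiopure with O5 and O6 already differentiated, and offers an ene pathway to the oxidant. Face selectivity rests on a contest between hydroxyl steering and silyl bulk. The key step creates no absolute configuration.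
- Comparison: the chosen plan creates the absolute configuration catalytically from an achiral intermediate and gets the trans O1/O4 relationship without an inversion step.

Key step: step 5

Assumption: the sense of induction of the bis-hydroxamate catalyst with this new substrate is not assigned in advance; L* denotes the ligand enantiomer (from (R,R)- or (S,S)-trans-cyclohexane-1,2-diamine, both available) that leads to the (1R,2R,6S) epoxide 10, to be identified in the first run.

## Route

Step 1
Reactants: 1 4-methoxyphenol
Product: 2 4,4-dimethoxycyclohexa-2,5-dien-1-one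
Conditions: PhI(OAc)2 (1.1 equiv), MeOH, 0 °C to rt
Reagents that add atoms: methanol, CO
Why: Oxidative dearomatisation of a para-alkoxyphenol: the phenol oxygen binds the aryliodane, and methanol attacks the para carbon as iodobenzene leaves, giving the quinone monoketal; no stereocentre is formed.

Step 2
Reactants: 2 4,4-dimethoxycyclohexa-2,5-dien-1-one; 3 chloromethyl(isopropoxy)dimethylsilane
Product: 5 4,4-dimethoxy-1-{[dimethyl(propan-2-yloxy)silyl]methyl}cyclohexa-2,5-dien-1-ol, via Grignard reagent 4 (not isolated)
Conditions: 3, Mg turnings, cat. BrCH2CH2Br, THF, rt to 40 °C; then 2, THF, −78 to 0 °C; pH 7 phosphate buffer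
Reagents that add atoms: none
Why: Grignard 1,2-addition of a hard α-silyl carbanion to the cross-conjugated ketone of a quinone monoketal (Tamao hydroxymethylation, first stage). The product is achiral and is kept away from acid so that neither the ketal nor the β-hydroxysilane (Peterson elimination) is lost.

Step 3
Reactants: 5 4,4-dimethoxy-1-{[dimethyl(propan-2-yloxy)silyl]methyl}cyclohexa-2,5-dien-1-ol
Product: 6 1-(hydroxymethyl)-4,4-dimethoxycyclohexa-2,5-dien-1-ol
Conditions: 30% aq H2O2, KF, KHCO3, THF/MeOH (1:1), rt
Reagents that add atoms: hydrogen peroxide, OO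
Why: Tamao oxidation: the alkoxysilane is activated by fluoride, hydroperoxide adds to silicon and the CH2 group migrates from Si to O. The bicarbonate buffer spares the ketal and the unactivated alkenes.

Step 4
Reactants: 6 1-(hydroxymethyl)-4,4-dimethoxycyclohexa-2,5-dien-1-ol; 7 benzoyl chloride
Product: 8 (1-hydroxy-4,4-dimethoxycyclohexa-2,5-dien-1-yl)methyl benzoate
Conditions: 7 (1.05 equiv), Et3N, DMAP (5 mol %), CH2Cl2, −20 to 0 °C
Reagents that add atoms: none
Why: Acyl transfer to the primary hydroxyl is much faster than to the tertiary, doubly allylic one, so the mono-benzoate forms selectively. The basic medium protects the ketal.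

Step 5
Reactants: 8 (1-hydroxy-4,4-dimethoxycyclohexa-2,5-dien-1-yl)methyl benzoate; 9 tert-butyl hydroperoxide
Product: 10 [(1R,2R,6S)-2-hydroxy-5,5-dimethoxy-7-oxabicyclo[4.1.0]hept-3-en-2-yl]methyl benzoate (oxirane at C5–C6, syn to the C1 hydroxyl)
Conditions: Hf(OtBu)4 (10 mol %), L* (12 mol %; N,N'-dihydroxy-N,N'-bis(2,2-diphenylacetyl)-trans-cyclohexane-1,2-diamine, single enantiomer), 9 (1.1 equiv, anhydrous in decane), MgO (20 mol %), toluene, 0 °C to rt
Reagents that add atoms: none
Why: The tertiary C1 hydroxyl exchanges for a tert-butoxide on tetravalent hafnium held by the C2-symmetric bis-hydroxamate, 9 binds the same metal, and the electrophilic peroxide oxygen passes intramolecularly to one of the two ring alkenes, both allylic to the bound alkoxide. The closest known reaction type is the hydroxyl-directed asymmetric epoxidation of tertiary allylic alcohols with bis-hydroxamic acid complexes of hafnium and vanadium, together with the desymmetrising epoxidation of divinyl carbinols; 8 is a cyclic, untested member of that class. The oxirane closes in one concerted, suprafacial oxygen-atom transfer (a [2+1] addition) that forms C5–O and C6–O together, so the ring fusion is necessarily cis. The face is fixed by the tether: oxygen can only arrive from the side of the metal-bound C1 alkoxide, which puts the oxirane syn to the C1 hydroxyl and sets C5 and C6 relative to C1. Which enantiotopic alkene reacts is decided by the chiral ligand alone, and that choice makes C1 stereogenic, so all three stereocentres come from one selection. The step needs group selectivity (ligand), face selectivity (alkoxide delivery) and mono- over bis-epoxidation; the last is helped by limiting 9 and by the fact that the major enantiomer keeps the alkene the catalyst disfavours, while the minor enantiomer keeps the favoured one and is consumed preferentially, which should raise the enantiomeric purity of 10. The dimethyl ketal keeps both alkenes electron-rich enough for an electrophilic peroxide, the quaternary C1 rules out rearomatisation, and MgO buffers the Lewis acid so that the ketal and the doubly allylic carbinol are not ionised.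

Step 6
Reactants: 10 [(1R,2R,6S)-2-hydroxy-5,5-dimethoxy-7-oxabicyclo[4.1.0]hept-3-en-2-yl]methyl benzoate
Product: 13 [(1R,5S,6S)-1,5,6-trihydroxy-4-oxocyclohex-2-en-1-yl]methyl benzoate, via epoxy enone 11 (not isolated), via dioxanylium ion 12 (not isolated)
Conditions: HClO4 (70% aq, 0.3 equiv), THF/H2O (9:1), 0 °C to rt; NaHCO3 to pH 6–7
Reagents that add atoms: water, O
Why: Neighbouring-group-assisted epoxide hydrolysis: acid first unmasks the C4 ketone (11), then the carbonyl oxygen of the C7 benzoate, held on the face opposite the protonated oxirane, attacks C6 in a 6-exo displacement with inversion (12), and water opens 12 to the hydroxy ester, the primary benzoate being the thermodynamically preferred regioisomer. C5 keeps its oxygen and configuration, so O6 ends trans to both O5 and O1.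

Step 7
Reactants: 13 [(1R,5S,6S)-1,5,6-trihydroxy-4-oxocyclohex-2-en-1-yl]methyl benzoate
Product: 14 [(1R,5S,6S)-1-hydroxy-4-oxo-5,6-[(1,1,3,3-tetraisopropyldisiloxane-1,3-diyl)bis(oxy)]cyclohex-2-en-1-yl]methyl benzoate
Conditions: (iPr2SiCl)2O (1.05 equiv), imidazole (2.5 equiv), DMF, 0 °C to rt
Reagents that add atoms: 1,3-dichloro-1,1,3,3-tetraisopropyldisiloxane, CC(C)[Si](Cl)(C(C)C)O[Si](Cl)(C(C)C)C(C)C
Why: Cyclic disiloxane protection of a trans-vicinal diol: the reagent silylates a secondary hydroxyl and closes a seven-membered ring onto its neighbour, while the tertiary C1 hydroxyl does not react with a diisopropylsilyl chloride. The trans-fused ring can only exist on the diequatorial diol, which locks the ring conformation for the next step.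

Step 8
Reactants: 14 [(1R,5S,6S)-1-hydroxy-4-oxo-5,6-[(1,1,3,3-tetraisopropyldisiloxane-1,3-diyl)bis(oxy)]cyclohex-2-en-1-yl]methyl benzoate
Product: 15 [(1R,4S,5R,6S)-1,4-dihydroxy-5,6-[(1,1,3,3-tetraisopropyldisiloxane-1,3-diyl)bis(oxy)]cyclohex-2-en-1-yl]methyl benzoate (C4 hydroxyl on the bottom face, trans to O5)
Conditions: NaBH4 (1.2 equiv), CeCl3·7H2O (1.2 equiv), MeOH, −78 °C
Reagents that add atoms: none
Why: Luche reduction: the borohydride/trivalent cerium system adds 1,2 to the enone. With O5 and O6 locked equatorial the C5–H is axial on the bottom face, so axial hydride attack comes from the top face, past only the axial C6–H, and places the new C4 hydroxyl equatorial on the bottom face, trans to O5.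

Step 9
Reactants: 15 [(1R,4S,5R,6S)-1,4-dihydroxy-5,6-[(1,1,3,3-tetraisopropyldisiloxane-1,3-diyl)bis(oxy)]cyclohex-2-en-1-yl]methyl benzoate; 7 benzoyl chloride
Product: 16 [(1R,4S,5R,6S)-4-(benzoyloxy)-1-hydroxy-5,6-[(1,1,3,3-tetraisopropyldisiloxane-1,3-diyl)bis(oxy)]cyclohex-2-en-1-yl]methyl benzoate
Conditions: 7 (1.5 equiv), pyridine, DMAP (10 mol %), CH2Cl2, 0 °C to rt
Reagents that add atoms: none
Why: DMAP-catalysed acylation of the only accessible hydroxyl; the tertiary C1 carbinol is inert under these conditions and the C4–O bond is not broken, so the configuration is kept.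

Step 10
Reactants: 16 [(1R,4S,5R,6S)-4-(benzoyloxy)-1-hydroxy-5,6-[(1,1,3,3-tetraisopropyldisiloxane-1,3-diyl)bis(oxy)]cyclohex-2-en-1-yl]methyl benzoate
Product: 17 [(1R,4S,5S,6S)-4-(benzoyloxy)-1,5,6-trihydroxycyclohex-2-en-1-yl]methyl benzoate (kweichowenol B)
Conditions: HF·pyridine, THF/pyridine, 0 °C to rt
Reagents that add atoms: none
Why: Fluoride-induced Si–O cleavage under buffered, slightly acidic conditions removes the disiloxane bridge without forming alkoxides, so neither benzoate should migrate and no stereocentre is touched.

## Compound list

1 | 4-methoxyphenol | COc1ccc(O)cc1 | starting material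
2 | 4,4-dimethoxycyclohexa-2,5-dien-1-one | COC1(OC)C=CC(=O)C=C1 | intermediate
3 | chloromethyl(isopropoxy)dimethylsilane | CC(C)O[Si](C)(C)CCl | starting material
4 | {[dimethyl(propan-2-yloxy)silyl]methyl}magnesium chloride (not isolated) | CC(C)O[Si](C)(C)C[Mg]Cl | intermediate
5 | 4,4-dimethoxy-1-{[dimethyl(propan-2-yloxy)silyl]methyl}cyclohexa-2,5-dien-1-ol | COC1(OC)C=CC(O)(C[Si](C)(C)OC(C)C)C=C1 | intermediate
6 | 1-(hydroxymethyl)-4,4-dimethoxycyclohexa-2,5-dien-1-ol | COC1(OC)C=CC(O)(CO)C=C1 | intermediate
7 | benzoyl chloride | O=C(Cl)c1ccccc1 | starting material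
8 | (1-hydroxy-4,4-dimethoxycyclohexa-2,5-dien-1-yl)methyl benzoate | COC1(OC)C=CC(O)(COC(=O)c2ccccc2)C=C1 | intermediate
9 | tert-butyl hydroperoxide | CC(C)(C)OO | starting material
10 | [(1R,2R,6S)-2-hydroxy-5,5-dimethoxy-7-oxabicyclo[4.1.0]hept-3-en-2-yl]methyl benzoate | O=C(OC[C@]1(O)C=CC(OC)(OC)[C@H]2O[C@@H]12)c1ccccc1 | intermediate
11 | [(1R,2R,6S)-2-hydroxy-5-oxo-7-oxabicyclo[4.1.0]hept-3-en-2-yl]methyl benzoate (not isolated) | O=C(OC[C@]1(O)C=CC(=O)[C@H]2O[C@@H]12)c1ccccc1 | intermediate
12 | (4aR,8S,8aS)-4a,8-dihydroxy-7-oxo-2-phenyl-4a,7,8,8a-tetrahydro-4H-1,3-benzodioxin-2-ylium, cis-fused (not isolated) | [C+]1(c2ccccc2)OC[C@]2(O)C=CC(=O)[C@@H](O)[C@@H]2O1 | intermediate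
13 | [(1R,5S,6S)-1,5,6-trihydroxy-4-oxocyclohex-2-en-1-yl]methyl benzoate | O=C(OC[C@]1(O)C=CC(=O)[C@@H](O)[C@@H]1O)c1ccccc1 | intermediate
14 | [(1R,5S,6S)-1-hydroxy-4-oxo-5,6-[(1,1,3,3-tetraisopropyldisiloxane-1,3-diyl)bis(oxy)]cyclohex-2-en-1-yl]methyl benzoate | O=C(OC[C@]1(O)C=CC(=O)[C@@H](O[Si](C(C)C)(C(C)C)O[Si]2(C(C)C)C(C)C)[C@@H]1O2)c1ccccc1 | intermediate
15 | [(1R,4S,5R,6S)-1,4-dihydroxy-5,6-[(1,1,3,3-tetraisopropyldisiloxane-1,3-diyl)bis(oxy)]cyclohex-2-en-1-yl]methyl benzoate | O=C(OC[C@]1(O)C=C[C@H](O)[C@@H](O[Si](C(C)C)(C(C)C)O[Si]2(C(C)C)C(C)C)[C@@H]1O2)c1ccccc1 | intermediate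
16 | [(1R,4S,5R,6S)-4-(benzoyloxy)-1-hydroxy-5,6-[(1,1,3,3-tetraisopropyldisiloxane-1,3-diyl)bis(oxy)]cyclohex-2-en-1-yl]methyl benzoate | O=C(OC[C@]1(O)C=C[C@H](OC(=O)c2ccccc2)[C@@H](O[Si](C(C)C)(C(C)C)O[Si]3(C(C)C)C(C)C)[C@@H]1O3)c1ccccc1 | intermediate
17 | [(1R,4S,5S,6S)-4-(benzoyloxy)-1,5,6-trihydroxycyclohex-2-en-1-yl]methyl benzoate (kweichowenol B) | O=C(OC[C@]1(O)C=C[C@H](OC(=O)c2ccccc2)[C@@H](O)[C@@H]1O)c1ccccc1 | target

## Step count and least certain steps

Total step count: 10. Longest linear sequence: 10 steps (1 to 17); 3, 7 and 9 are purchased.

Step 5 (key step). The most likely failure is weak discrimination between the two enantiotopic alkenes: both are held rigidly in one flat ring and differ only in how they sit in the ligand pocket. Lewis-acid ionisation of the ketal or of the doubly allylic carbinol, and over-oxidation to the bis-epoxide, are further risks.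

Fallback: the order of events is reversed, so that the epoxide is made by a nucleophilic asymmetric epoxidation and the carbinol centre is then set by the substrate. It sets out from 2. Tartrate-mediated nucleophilic epoxidation of the quinone monoketal (trityl hydroperoxide, NaHMDS, diisopropyl tartrate of the appropriate hand, toluene, −50 °C) should desymmetrise the dienone to (1R,6S)-5,5-dimethoxy-7-oxabicyclo[4.1.0]hept-3-en-2-one F1. Grignard reagent 4 should then add 1,2 to the ketone from the face opposite the oxirane, giving the silane (1R,2S,6S)-2-{[dimethyl(propan-2-yloxy)silyl]methyl}-5,5-dimethoxy-7-oxabicyclo[4.1.0]hept-3-en-2-ol F2 with the hydroxyl syn to the oxirane. Tamao oxidation as in step 3 would give the epoxy diol (1R,2R,6S)-2-(hydroxymethyl)-5,5-dimethoxy-7-oxabicyclo[4.1.0]hept-3-en-2-ol F3, and primary benzoylation with 7 as in step 4 comes back to the route at 10.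

Step 6. Once the ketone is unmasked the oxirane is an α,β-epoxy ketone: it is less basic, and external water may attack C5 (α to the carbonyl) in competition with the internal benzoate at C6. The β-hydroxy ketone product can dehydrate, and the benzoyl group may partly end on O6. A low-water medium (TFA in CH2Cl2 with a few equivalents of water) would be tried first.

Fallback: the oxygen is delivered under basic conditions with the ketal left in place. It sets out from 10. Methanolysis (K2CO3, MeOH, 0 °C) removes the benzoate and gives the epoxy diol F3 already described. Cs2CO3 under CO2 in DMF with 4 Å sieves converts the primary alkoxide into a carbonate anion that opens the oxirane at C6 from the bottom face (6-exo), giving the cyclic carbonate (4aR,8S,8aS)-4a,8-dihydroxy-7,7-dimethoxy-4a,7,8,8a-tetrahydro-4H-1,3-benzodioxin-2-one F4. K2CO3 in MeOH cleaves the carbonate to the tetrol (1S,2S,3R)-3-(hydroxymethyl)-6,6-dimethoxycyclohex-4-ene-1,2,3-triol F5. Low-temperature benzoylation of the primary hydroxyl (7, 2,4,6-collidine, CH2Cl2, −40 °C) gives [(1R,5S,6S)-1,5,6-trihydroxy-4,4-dimethoxycyclohex-2-en-1-yl]methyl benzoate F6, and mild aqueous acid (PPTS, acetone/H2O) hydrolyses the ketal and comes back to the route at 13.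

Step 7. The reagent may bridge the wrong pair of hydroxyls or stop at a mono-silyl chloride because O6 is flanked by the quaternary C1, and imidazole may enolise the α-ketol (epimerisation at C5 or loss of O6).

Fallback: the diol protection is given up. It sets out from 13. Luche reduction of the unprotected keto triol (NaBH4, CeCl3·7H2O, MeOH, −78 °C; cerium chelation of the C4 carbonyl and the equatorial O5 hydroxyl, axial hydride attack) should give the tetrol [(1R,4S,5R,6S)-1,4,5,6-tetrahydroxycyclohex-2-en-1-yl]methyl benzoate F7. Site-selective benzoylation of its only allylic and least hindered secondary hydroxyl (7, 1.0 equiv, 2,4,6-collidine, CH2Cl2, −40 °C) would then give the target directly, coming back to the route at 17.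

Step 8. Facial selectivity may be poor if the seven-membered disiloxane distorts the half-chair, or if the pseudo-axial C7 arm and the cerium-bound C1 hydroxyl change the preferred trajectory; the result would be the C4 epimer.

Fallback: the epimer is made productive by a stereoinvertive esterification. It sets out from 14. The C4-epimeric alcohol [(1R,4R,5R,6S)-1,4-dihydroxy-5,6-[(1,1,3,3-tetraisopropyldisiloxane-1,3-diyl)bis(oxy)]cyclohex-2-en-1-yl]methyl benzoate F8, separated from 15 or made on purpose with a bulky 1,2-selective hydride (DIBAL-H, −78 °C), is subjected to Mitsunobu esterification (benzoic acid, PPh3, DIAD, THF, 0 °C). This installs the O4 benzoate with inversion and comes back to the route at 16, one step beyond 15.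

## Further compounds

F1 | step 5 | (1R,6S)-5,5-dimethoxy-7-oxabicyclo[4.1.0]hept-3-en-2-one | O=C1C=CC(OC)(OC)[C@H]2O[C@@H]12
F2 | step 5 | (1R,2S,6S)-2-{[dimethyl(propan-2-yloxy)silyl]methyl}-5,5-dimethoxy-7-oxabicyclo[4.1.0]hept-3-en-2-ol | CC(C)O[Si](C)(C)C[C@]1(O)C=CC(OC)(OC)[C@H]2O[C@@H]12
F3 | step 5 | (1R,2R,6S)-2-(hydroxymethyl)-5,5-dimethoxy-7-oxabicyclo[4.1.0]hept-3-en-2-ol | OC[C@]1(O)C=CC(OC)(OC)[C@H]2O[C@@H]12
F4 | step 6 | (4aR,8S,8aS)-4a,8-dihydroxy-7,7-dimethoxy-4a,7,8,8a-tetrahydro-4H-1,3-benzodioxin-2-one | O=C1OC[C@]2(O)C=CC(OC)(OC)[C@@H](O)[C@@H]2O1
F5 | step 6 | (1S,2S,3R)-3-(hydroxymethyl)-6,6-dimethoxycyclohex-4-ene-1,2,3-triol | OC[C@]1(O)C=CC(OC)(OC)[C@@H](O)[C@@H]1O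
F6 | step 6 | [(1R,5S,6S)-1,5,6-trihydroxy-4,4-dimethoxycyclohex-2-en-1-yl]methyl benzoate | O=C(OC[C@]1(O)C=CC(OC)(OC)[C@@H](O)[C@@H]1O)c1ccccc1
F7 | step 7 | [(1R,4S,5R,6S)-1,4,5,6-tetrahydroxycyclohex-2-en-1-yl]methyl benzoate | O=C(OC[C@]1(O)C=C[C@H](O)[C@@H](O)[C@@H]1O)c1ccccc1
F8 | step 8 | [(1R,4R,5R,6S)-1,4-dihydroxy-5,6-[(1,1,3,3-tetraisopropyldisiloxane-1,3-diyl)bis(oxy)]cyclohex-2-en-1-yl]methyl benzoate | O=C(OC[C@]1(O)C=C[C@@H](O)[C@@H](O[Si](C(C)C)(C(C)C)O[Si]2(C(C)C)C(C)C)[C@@H]1O2)c1ccccc1
A1 | alternative 1 | 3-hydroxy-2H-pyran-2-one | O=c1occcc1O
A2 | alternative 1 | (E)-hex-3-ene-2,5-dione | CC(=O)/C=C/C(C)=O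
A3 | alternative 1 | 7,8-diacetyl-4-hydroxy-2-oxabicyclo[2.2.2]oct-5-en-3-one (acetyl on the future C5 syn to the etheno bridge, acetyl on the future C6 syn to the lactone bridge) | O=C1[C@]2(O)C=C[C@H](O1)[C@@H](C(C)=O)[C@@H]2C(C)=O
A4 | alternative 2 | (2R,3S,4Z)-3,7-bis(benzoyloxy)-2-[(tert-butyldimethylsilyl)oxy]-6-oxohept-4-enal | O=C[C@H](O[Si](C)(C)C(C)(C)C)[C@@H](OC(=O)c1ccccc1)/C=C\C(=O)COC(=O)c1ccccc1
A5 | alternative 2 | [(1R,4S,5R)-4-(benzoyloxy)-5-[(tert-butyldimethylsilyl)oxy]-1-hydroxy-6-oxocyclohex-2-en-1-yl]methyl benzoate | O=C(OC[C@]1(O)C=C[C@H](OC(=O)c2ccccc2)[C@@H](O[Si](C)(C)C(C)(C)C)C1=O)c1ccccc1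
A6 | alternative 3 | [(5R,6R)-6-[(tert-butyldimethylsilyl)oxy]-5-hydroxycyclohexa-1,3-dien-1-yl]methyl benzoate | O=C(OCC1=CC=C[C@@H](O)[C@@H]1O[Si](C)(C)C(C)(C)C)c1ccccc1
A7 | alternative 3 | {8-[(tert-butyldimethylsilyl)oxy]-7-hydroxy-2,3-dioxabicyclo[2.2.2]oct-5-en-1-yl}methyl benzoate (peroxide bridge syn to the hydroxyl, anti to the silyl ether) | O=C(OC[C@]1(OO2)C=C[C@@H]2[C@@H](O)[C@@H]1O[Si](C)(C)C(C)(C)C)c1ccccc1
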